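A direct plan would arylate 2,3-dimethylbuta-1,3-diene twice by Mizoroki–Heck reactions to the (E,E)-diaryl diene A1, reduce both alkenes in one iridium-catalysed asymmetric hydrogenation to the (2R,3R)-dibenzylbutane A2, oxidise one benzylic CH2 to the acetate (diacetate A3) and then free the phenol.
- Weakest: the late benzylic C–H acetoxylation. It would have to choose C7 over C7' (two electron-rich benzylic CH2 groups that differ only in a remote OCH3/OAc), set C7 by acyclic 1,2-induction alone and stop before the ketone, without close precedent and on the most valuable intermediate.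
- Weak: the double hydrogenation that sets C8 and C8' on a hindered conjugated diene. The second alkene is reduced on a chiral mono-ene, and every mismatch gives the anti isomer, which is hard to remove.
- Weak: the first Heck arylation of a volatile diene, where β-hydride loss toward the methyl groups and double arylation give isomer mixtures at the start of a linear sequence.

**Retrosynthetic overview** (lignan numbering: ring A = 3,4-dimethoxyphenyl on C7, ring B = 4-hydroxy-3-methoxyphenyl on C7', methyls C9 on C8 and C9' on C8')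
- C8' carries a methyl (C9') and the benzyl group C7'H2–ring B, so it is carried as the 1,1-disubstituted alkene C8'=C9'H2, homoallylic to the C7 hydroxyl; hydroxyl-directed hydrogenation turns it into the C8' stereocenter and the C9' methyl.
- The C8'–C7' bond is cut next: Suzuki coupling of an alkenyl boronate at C8' with a ring B benzylic chloride.
- The C7–C8 bond, the C7–O bond, both stereocenters C7 and C8 and the boron handle on C8' come from one copper-catalysed three-component coupling of veratraldehyde, buta-1,2-diene and B2pin2.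
- No ring is closed: rings A and B are bought and the chain is built between them in the order C7–C8, C8'–C7', then the C8' center.
- The C7 oxygen comes from the aldehyde (no C–H oxidation), C8' is set by delivery from the C7 hydroxyl on one isolated alkene (no diene hydrogenation), and no Heck reaction on a volatile diene is needed.

Key step: step 2

Assumption: (R,R)-Ph-BPE is taken as the ligand antipode that gives the (1R,2S) series in step 2; if the sense of induction is the opposite, the (S,S) ligand is used and nothing else changes.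

Step 1
Reactants: 1 [4-(benzyloxy)-3-methoxyphenyl]methanol
Product: 2 1-(benzyloxy)-4-(chloromethyl)-2-methoxybenzene
Conditions: SOCl2 (1.2 equiv), DMF (cat.), CH2Cl2, 0 °C, 1 h; used without storage
Reagents that add atoms: thionyl chloride, O=S(Cl)Cl
Why: Deoxychlorination of an electron-rich benzylic alcohol with thionyl chloride (chlorosulfite, then displacement by chloride) gives the benzylic electrophile for step 3; no stereocenter is formed.

Step 2
Reactants: 3 3,4-dimethoxybenzaldehyde; 4 buta-1,2-diene; 5 bis(pinacolato)diboron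
Product: 7 (1R,2S)-1-(3,4-dimethoxyphenyl)-2-methyl-3-(4,4,5,5-tetramethyl-1,3,2-dioxaborolan-2-yl)but-3-en-1-ol, via its O-pinacolboryl ether 6 (not isolated)
Conditions: CuCl (5 mol %), (R,R)-Ph-BPE (5.5 mol %), NaOt-Bu (20 mol %), 4 (3 equiv, condensed), 5 (1.1 equiv), THF, 22 °C, sealed vessel, 12 h; then aq. NH4Cl
Reagents that add atoms: none
Why: The copper–boryl complex (from CuOt-Bu and B2pin2) adds across the terminal C=C of the allene with boron on the central carbon, on the side away from the methyl group, and the 2-boryl allylcopper keeps CH3 cis to CH2Cu because the other geometry would press the methyl against the Bpin group (A(1,2) strain). This allylcopper adds at its γ-carbon to the aldehyde through a closed six-membered chair transition state, which forms the C7–C8 bond, and the copper alkoxide is then borylated by B2pin2, which returns the copper–boryl complex. The closest known reaction type is the copper/bisphosphine-catalysed enantioselective three-component coupling of B2pin2, monosubstituted allenes and aldehydes to 2-boryl homoallylic alcohols. No ring is closed. C7 and C8 are set together: the syn relation follows from the (Z)-type allylcopper geometry in the chair, and the absolute sense from the chiral bisphosphine, which selects the aldehyde face. The step needs the copper–boryl species to add to the allene faster than to the C=O group (ligand and excess allene), γ- over α-attack (the six-membered transition state) and a single allyl geometry (the Bpin group on C8').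

Step 3
Reactants: 7 (1R,2S)-1-(3,4-dimethoxyphenyl)-2-methyl-3-(4,4,5,5-tetramethyl-1,3,2-dioxaborolan-2-yl)but-3-en-1-ol; 2 1-(benzyloxy)-4-(chloromethyl)-2-methoxybenzene
Product: 8 (1R,2S)-3-{[4-(benzyloxy)-3-methoxyphenyl]methyl}-1-(3,4-dimethoxyphenyl)-2-methylbut-3-en-1-ol
Conditions: Pd(OAc)2 (3 mol %), SPhos (6 mol %), K3PO4 (3 equiv), toluene/H2O 20:1, 45 °C, 8 h
Reagents that add atoms: none
Why: Suzuki–Miyaura cross-coupling of an alkenyl pinacol boronate with a benzylic chloride (oxidative addition of C–Cl to zerovalent palladium, transmetalation, reductive elimination) forms the C8'–C7' bond and leaves C8'=C9'H2 in place; the mild base and low temperature should keep the skipped alkene out of conjugation, and C7 and C8 are not touched.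

Step 4
Reactants: 8 (1R,2S)-3-{[4-(benzyloxy)-3-methoxyphenyl]methyl}-1-(3,4-dimethoxyphenyl)-2-methylbut-3-en-1-ol
Product: 9 (1R,2S,3R)-4-[4-(benzyloxy)-3-methoxyphenyl]-1-(3,4-dimethoxyphenyl)-2,3-dimethylbutan-1-ol
Conditions: [Rh(nbd)(dppb)]BF4 (10 mol %), H2 (60 bar), CH2Cl2, 25 °C, 16 h
Reagents that add atoms: none
Why: Hydroxyl-directed homogeneous hydrogenation of a homoallylic alcohol with a cationic rhodium diphosphine catalyst: the C7 hydroxyl binds rhodium and H2 is delivered to the alkene face on its side, in the conformer where C8–H eclipses the C8'–C7' bond (least A(1,2) strain) and ring A points away, which sets C8' as R and turns =C9'H2 into the methyl; the high pressure should outrun double-bond migration.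

Step 5
Reactants: 9 (1R,2S,3R)-4-[4-(benzyloxy)-3-methoxyphenyl]-1-(3,4-dimethoxyphenyl)-2,3-dimethylbutan-1-ol
Product: 10 (1R,2S,3R)-4-[4-(benzyloxy)-3-methoxyphenyl]-1-(3,4-dimethoxyphenyl)-2,3-dimethylbutyl acetate
Conditions: Ac2O (2 equiv), pyridine (4 equiv), DMAP (5 mol %), CH2Cl2, 0 °C to rt
Reagents that add atoms: acetic anhydride, CC(=O)OC(C)=O
Why: DMAP-catalysed O-acetylation of the only free hydroxyl under non-acidic conditions, so the electron-rich benzylic C7–O bond is not ionised and C7 keeps its configuration.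

Step 6
Reactants: 10 (1R,2S,3R)-4-[4-(benzyloxy)-3-methoxyphenyl]-1-(3,4-dimethoxyphenyl)-2,3-dimethylbutyl acetate
Product: 11 (1R,2S,3R)-1-(3,4-dimethoxyphenyl)-4-(4-hydroxy-3-methoxyphenyl)-2,3-dimethylbutyl acetate
Conditions: H2 (1 atm), Pd/C (10 wt % Pd, 5 mol %), NaHCO3 (solid, 1 equiv), EtOAc, 20 °C, stopped when 10 is consumed
Reagents that add atoms: none
Why: Hydrogenolysis of the aryl benzyl ether on Pd/C, which should be much faster than cleavage of a secondary benzylic acetate in a neutral, bicarbonate-buffered, aprotic medium at 1 atm, frees the phenol of ring B without touching a stereocenter.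

**Compound list**
1 | [4-(benzyloxy)-3-methoxyphenyl]methanol | COc1cc(CO)ccc1OCc1ccccc1 | starting material
2 | 1-(benzyloxy)-4-(chloromethyl)-2-methoxybenzene | COc1cc(CCl)ccc1OCc1ccccc1 | intermediate
3 | 3,4-dimethoxybenzaldehyde | COc1ccc(C=O)cc1OC | starting material
4 | buta-1,2-diene | C=C=CC | starting material
5 | bis(pinacolato)diboron | CC1(C)OB(OC1(C)C)B1OC(C)(C)C(C)(C)O1 | starting material
6 | 2-{[(1R,2S)-1-(3,4-dimethoxyphenyl)-2-methyl-3-(4,4,5,5-tetramethyl-1,3,2-dioxaborolan-2-yl)but-3-en-1-yl]oxy}-4,4,5,5-tetramethyl-1,3,2-dioxaborolane | C=C(B1OC(C)(C)C(C)(C)O1)[C@H](C)[C@@H](OB1OC(C)(C)C(C)(C)O1)c1ccc(OC)c(OC)c1 | intermediate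
7 | (1R,2S)-1-(3,4-dimethoxyphenyl)-2-methyl-3-(4,4,5,5-tetramethyl-1,3,2-dioxaborolan-2-yl)but-3-en-1-ol | C=C(B1OC(C)(C)C(C)(C)O1)[C@H](C)[C@@H](O)c1ccc(OC)c(OC)c1 | intermediate
8 | (1R,2S)-3-{[4-(benzyloxy)-3-methoxyphenyl]methyl}-1-(3,4-dimethoxyphenyl)-2-methylbut-3-en-1-ol | COc1cc(CC(=C)[C@H](C)[C@@H](O)c2ccc(OC)c(OC)c2)ccc1OCc1ccccc1 | intermediate
9 | (1R,2S,3R)-4-[4-(benzyloxy)-3-methoxyphenyl]-1-(3,4-dimethoxyphenyl)-2,3-dimethylbutan-1-ol | COc1cc(C[C@@H](C)[C@H](C)[C@@H](O)c2ccc(OC)c(OC)c2)ccc1OCc1ccccc1 | intermediate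
10 | (1R,2S,3R)-4-[4-(benzyloxy)-3-methoxyphenyl]-1-(3,4-dimethoxyphenyl)-2,3-dimethylbutyl acetate | COc1cc(C[C@@H](C)[C@H](C)[C@@H](OC(C)=O)c2ccc(OC)c(OC)c2)ccc1OCc1ccccc1 | intermediate
11 | (1R,2S,3R)-1-(3,4-dimethoxyphenyl)-4-(4-hydroxy-3-methoxyphenyl)-2,3-dimethylbutyl acetate | COc1cc(C[C@@H](C)[C@H](C)[C@@H](OC(C)=O)c2ccc(OC)c(OC)c2)ccc1O | target

Total step count: 6. Longest linear sequence: 5 steps (3 → 7 → 8 → 9 → 10 → 11).

**Steps most likely to fail**

Step 2 (key step). The copper–boryl species may add to the aldehyde C=O instead of the allene, the small methyl-substituted allylcopper may lose its geometry and with it the syn relation, or face control may be low with an electron-rich aldehyde. The fallback sets out from 3 and uses auxiliary control: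
- A boron-mediated Evans syn-aldol reaction with (4R)-4-benzyl-3-propanoyl-1,3-oxazolidin-2-one (Bu2BOTf, i-Pr2NEt, CH2Cl2, −78 °C) would give (4R)-4-benzyl-3-[(2R,3R)-3-(3,4-dimethoxyphenyl)-3-hydroxy-2-methylpropanoyl]-1,3-oxazolidin-2-one F1.
- Transamination (AlMe3, MeNHOMe·HCl) would give the Weinreb amide (2R,3R)-3-(3,4-dimethoxyphenyl)-3-hydroxy-N-methoxy-N,2-dimethylpropanamide F2.
- Addition of {[4-(benzyloxy)-3-methoxyphenyl]methyl}magnesium chloride F3 (from 2 and Mg in THF, 3 equiv) would give the ketone (3R,4R)-1-[4-(benzyloxy)-3-methoxyphenyl]-4-(3,4-dimethoxyphenyl)-4-hydroxy-3-methylbutan-2-one F4.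
- Non-basic methylenation (Zn, CH2Br2, TiCl4, THF) comes back to the route at 8.

Step 4. The C8'=C9' double bond may migrate into conjugation with ring B before hydrogen is delivered, and the facial bias may be incomplete. The fallback sets out from 8 and uses the migration, with catalyst control instead of hydroxyl direction:
- Silylation (TBSOTf, 2,6-lutidine) would give tert-butyl{[(1R,2S)-3-{[4-(benzyloxy)-3-methoxyphenyl]methyl}-1-(3,4-dimethoxyphenyl)-2-methylbut-3-en-1-yl]oxy}dimethylsilane F5.
- Deliberate isomerisation (RuHCl(CO)(PPh3)3, toluene, 80 °C) would give the conjugated alkene tert-butyl{[(1R,2S,3E)-4-[4-(benzyloxy)-3-methoxyphenyl]-1-(3,4-dimethoxyphenyl)-2,3-dimethylbut-3-en-1-yl]oxy}dimethylsilane F6.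
- Asymmetric hydrogenation of this (E)-2-methyl-1-aryl alkene with [Ir(cod)((S)-tBu-PHOX)]BArF (H2, CH2Cl2) would give tert-butyl{[(1R,2S,3R)-4-[4-(benzyloxy)-3-methoxyphenyl]-1-(3,4-dimethoxyphenyl)-2,3-dimethylbutyl]oxy}dimethylsilane F7.
- TBAF comes back to the route at 9.

Step 6. Hydrogenolysis may also cleave the electron-rich benzylic C7–OAc bond. The fallback sets out from 9 and removes the benzyl group before the acetate exists:
- Debenzylation (H2, Pd/C, EtOAc) would give 4-[(2R,3S,4R)-4-(3,4-dimethoxyphenyl)-4-hydroxy-2,3-dimethylbutyl]-2-methoxyphenol F8.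
- Acetylation of both hydroxyls (Ac2O, pyridine, DMAP) would give (1R,2S,3R)-4-[4-(acetyloxy)-3-methoxyphenyl]-1-(3,4-dimethoxyphenyl)-2,3-dimethylbutyl acetate F9.
- Selective aminolysis of the aryl acetate (pyrrolidine, CH2Cl2, 0 °C) comes back to the route at 11.

**Further compounds**
F1 | step 2 | (4R)-4-benzyl-3-[(2R,3R)-3-(3,4-dimethoxyphenyl)-3-hydroxy-2-methylpropanoyl]-1,3-oxazolidin-2-one | O=C1OC[C@@H](Cc2ccccc2)N1C(=O)[C@H](C)[C@@H](O)c1ccc(OC)c(OC)c1
F2 | step 2 | (2R,3R)-3-(3,4-dimethoxyphenyl)-3-hydroxy-N-methoxy-N,2-dimethylpropanamide | CON(C)C(=O)[C@H](C)[C@@H](O)c1ccc(OC)c(OC)c1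
F3 | step 2 | {[4-(benzyloxy)-3-methoxyphenyl]methyl}magnesium chloride | COc1cc(C[Mg]Cl)ccc1OCc1ccccc1
F4 | step 2 | (3R,4R)-1-[4-(benzyloxy)-3-methoxyphenyl]-4-(3,4-dimethoxyphenyl)-4-hydroxy-3-methylbutan-2-one | COc1cc(CC(=O)[C@H](C)[C@@H](O)c2ccc(OC)c(OC)c2)ccc1OCc1ccccc1
F5 | step 4 | tert-butyl{[(1R,2S)-3-{[4-(benzyloxy)-3-methoxyphenyl]methyl}-1-(3,4-dimethoxyphenyl)-2-methylbut-3-en-1-yl]oxy}dimethylsilane | COc1cc(CC(=C)[C@H](C)[C@@H](O[Si](C)(C)C(C)(C)C)c2ccc(OC)c(OC)c2)ccc1OCc1ccccc1
F6 | step 4 | tert-butyl{[(1R,2S,3E)-4-[4-(benzyloxy)-3-methoxyphenyl]-1-(3,4-dimethoxyphenyl)-2,3-dimethylbut-3-en-1-yl]oxy}dimethylsilane | COc1cc(/C=C(\C)[C@H](C)[C@@H](O[Si](C)(C)C(C)(C)C)c2ccc(OC)c(OC)c2)ccc1OCc1ccccc1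
F7 | step 4 | tert-butyl{[(1R,2S,3R)-4-[4-(benzyloxy)-3-methoxyphenyl]-1-(3,4-dimethoxyphenyl)-2,3-dimethylbutyl]oxy}dimethylsilane | COc1cc(C[C@@H](C)[C@H](C)[C@@H](O[Si](C)(C)C(C)(C)C)c2ccc(OC)c(OC)c2)ccc1OCc1ccccc1
F8 | step 6 | 4-[(2R,3S,4R)-4-(3,4-dimethoxyphenyl)-4-hydroxy-2,3-dimethylbutyl]-2-methoxyphenol | COc1cc(C[C@@H](C)[C@H](C)[C@@H](O)c2ccc(OC)c(OC)c2)ccc1O
F9 | step 6 | (1R,2S,3R)-4-[4-(acetyloxy)-3-methoxyphenyl]-1-(3,4-dimethoxyphenyl)-2,3-dimethylbutyl acetate | COc1cc(C[C@@H](C)[C@H](C)[C@@H](OC(C)=O)c2ccc(OC)c(OC)c2)ccc1OC(C)=O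
A1 | direct plan | 4-[(1E,3E)-4-(3,4-dimethoxyphenyl)-2,3-dimethylbuta-1,3-dien-1-yl]-2-methoxyphenyl acetate | COc1cc(/C=C(\C)/C(C)=C/c2ccc(OC)c(OC)c2)ccc1OC(C)=O
A2 | direct plan | 4-[(2R,3R)-4-(3,4-dimethoxyphenyl)-2,3-dimethylbutyl]-2-methoxyphenyl acetate | COc1cc(C[C@@H](C)[C@H](C)Cc2ccc(OC)c(OC)c2)ccc1OC(C)=O
A3 | direct plan | (1R,2S,3R)-4-[4-(acetyloxy)-3-methoxyphenyl]-1-(3,4-dimethoxyphenyl)-2,3-dimethylbutyl acetate | COc1cc(C[C@@H](C)[C@H](C)[C@@H](OC(C)=O)c2ccc(OC)c(OC)c2)ccc1OC(C)=O
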